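## Retrosynthetic overview
1. The three ArOMe groups are installed last and together, by C–Br to C–OMe exchange on a tribromo bisphenol. Bromine serves as a masked methoxy group and keeps ring B unreactive until then.
2. The tetrahydrofuran C2–O bond comes from acid cyclodehydration of a benzylic 1,4-diol, which gives the thermodynamic all-trans isomer. The C2–aryl bond comes from a ring A Grignard reagent and a trans-3-methyl-4-benzyl-γ-butyrolactone.
3. The C3 methyl comes from anti enolate methylation. The lactone comes from an enantioselective carbonylative ring expansion (four- to five-membered) of a prochiral 3-benzyloxetane, which sets C4 and brings in C2.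
4. The 3-benzyloxetane comes from a Negishi coupling of 3-(iodomethyl)oxetane with O-protected 4-bromophenol.
5. Ring order: oxetane (bought), then γ-butyrolactone (ring expansion), then opening by ArMgBr, then tetrahydrofuran (final closure). Both arenes are bought.

In step 2 the ligand antipode is chosen so that the (R)-lactone is formed. The sense of induction has to be fixed by a first experiment.

## Route

Step 1
Reactants: 1 3-(iodomethyl)oxetane; 2 1-bromo-4-tert-butoxybenzene
Product: 4 3-(4-tert-butoxybenzyl)oxetane, via oxetan-3-ylmethylzinc iodide 3 (not isolated)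
Conditions: 1, Zn dust, LiCl, THF, 40 °C; then 2, Pd(OAc)2 (2 mol%), SPhos (4 mol%), THF, 50 °C
Reagents that add atoms: none
Why: Negishi coupling, in which LiCl-assisted zinc insertion into the primary C–I bond gives a stable alkylzinc that zerovalent palladium/SPhos joins to the electron-rich aryl bromide faster than β-hydride elimination, while the oxetane and the tert-butyl ether are inert and no stereocentre is formed.

Step 2
Reactants: 4 3-(4-tert-butoxybenzyl)oxetane
Product: 5 (4R)-4-(4-tert-butoxybenzyl)oxolan-2-one
Conditions: [(salen)Al(THF)2][Co(CO)4] (5 mol%, enantiomer giving the (R)-lactone; salen = trans-N,N'-bis(3,5-di-tert-butylsalicylidene)cyclohexane-1,2-diaminate), CO (60 bar), DME, 60 °C, 24 h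
Reagents that add atoms: carbon monoxide [C-]#[O+]
Why: Proposed new method: enantioselective desymmetrising ring-expansion carbonylation of a prochiral 3-substituted oxetane, in which the chiral aluminium cation binds the ring oxygen, the Co(CO)4 anion opens one of the two enantiotopic CH2–O bonds by SN2 attack (this choice fixes C4 as R), the alkyl group shifts from cobalt to a CO ligand (1,2-migratory insertion) and the aluminium alkoxide closes on the acylcobalt to release the five-membered lactone and the ion pair; the closest known reaction types are the [Lewis acid][Co(CO)4]-catalysed ring-expansion carbonylation of epoxides to β-lactones (including meso-epoxide desymmetrisation), the non-asymmetric carbonylation of parent oxetane to γ-butyrolactone, and chiral-Lewis-acid desymmetrising openings of 3-substituted oxetanes by other nucleophiles.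

Step 3
Reactants: 5 (4R)-4-(4-tert-butoxybenzyl)oxolan-2-one
Product: 6 (3R,4R)-4-(4-tert-butoxybenzyl)-3-methyloxolan-2-one
Conditions: LDA (1.05 equiv), THF, −78 °C; MeI (1.2 equiv), −78 → −40 °C
Reagents that add atoms: methyl iodide CI
Why: Lithium enolate alkylation, in which MeI approaches the planar lactone enolate on the face away from the C4 benzyl group, so the 3,4-trans (3R) product, which is also the thermodynamic epimer, forms with high selectivity.

Step 4
Reactants: 6 (3R,4R)-4-(4-tert-butoxybenzyl)-3-methyloxolan-2-one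
Product: 7 (3R,4R)-4-(3,5-dibromo-4-hydroxybenzyl)-3-methyloxolan-2-one
Conditions: Br2 (2.05 equiv), CH2Cl2–AcOH 4:1, 0 °C → rt, 1 h; aq Na2S2O3
Reagents that add atoms: bromine BrBr
Why: Electrophilic aromatic bromination with acidolysis, in which HBr from the first substitution cleaves the acid-labile aryl tert-butyl ether and the freed phenol takes bromine at both open ortho positions (para is blocked), after which the ring is deactivated and the lactone stereocentres are untouched.

Step 5
Reactants: 7 (3R,4R)-4-(3,5-dibromo-4-hydroxybenzyl)-3-methyloxolan-2-one; 8 2-(4-bromophenoxy)oxane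
Product: 12 (2R,3R,4R)-4-(3,5-dibromo-4-hydroxybenzyl)-2-(4-hydroxyphenyl)-3-methyloxolane, via aryl Grignard reagent 9 (not isolated), via hydroxy ketone 10 (not isolated), via benzylic diol 11 (not isolated)
Conditions: 8, Mg, THF, 40 °C (gives 9); 7, i-PrMgCl (1.0 equiv), THF, −40 °C, then 9 (1.4 equiv), −40 → 0 °C; MeOH, NaBH4, 0 °C → rt; 2 M aq HCl to pH 1, rt, 3 h
Reagents that add atoms: none
Why: Grignard addition to the lactone, borohydride reduction and SN1 cyclodehydration in one flask, in which acid removes the THP group and ionises the p-hydroxybenzylic alcohol to a quinone-methide-type cation that the primary OH captures reversibly (5-exo) to place the aryl group trans to the C3 methyl (2R, the all-trans thermodynamic isomer), while the aryl bromides tolerate ArMgBr and the brominated ring B is too deactivated for Friedel–Crafts closure to an aryltetralin.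

Step 6
Reactants: 12 (2R,3R,4R)-4-(3,5-dibromo-4-hydroxybenzyl)-2-(4-hydroxyphenyl)-3-methyloxolane
Product: 13 (2R,3R,4R)-2-(3-bromo-4-hydroxyphenyl)-4-(3,5-dibromo-4-hydroxybenzyl)-3-methyloxolane
Conditions: NBS (1.00 equiv, added over 1 h), CH2Cl2–MeCN, −40 → −10 °C, dark
Reagents that add atoms: N-bromosuccinimide O=C1CCC(=O)N1Br
Why: Electrophilic aromatic bromination, in which only ring A has free positions ortho to a phenol OH and the first bromine lowers its reactivity, so one equivalent of NBS at low temperature stops at the monobromide without touching ring B or any stereocentre.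

Step 7
Reactants: 13 (2R,3R,4R)-2-(3-bromo-4-hydroxyphenyl)-4-(3,5-dibromo-4-hydroxybenzyl)-3-methyloxolane
Product: 14 (2R,3R,4R)-2-(4-hydroxy-3-methoxyphenyl)-4-(4-hydroxy-3,5-dimethoxybenzyl)-3-methyloxolane (CID53359708)
Conditions: NaOMe (12 equiv), CuBr (0.3 equiv), MeOH–DMF, 105 °C, Ar, sealed tube, 8 h; 1 M HCl work-up
Reagents that add atoms: sodium methoxide [Na+].[O-]C
Why: Ullmann-type copper-catalysed methoxylation of o-bromophenoxides, the reaction that turns bromocresols and bromovanillin into guaiacyl and syringyl units, exchanges all three C–Br bonds at once, and the only base-labile centre (C2, through the quinone methide) can only re-close to the same all-trans isomer.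

## Compound list
1 | 3-(iodomethyl)oxetane | ICC1COC1 | starting material
2 | 1-bromo-4-tert-butoxybenzene | CC(C)(C)Oc1ccc(Br)cc1 | starting material
3 | (oxetan-3-ylmethyl)zinc iodide | I[Zn]CC1COC1 | intermediate
4 | 3-(4-tert-butoxybenzyl)oxetane | CC(C)(C)Oc1ccc(CC2COC2)cc1 | intermediate
5 | (4R)-4-(4-tert-butoxybenzyl)oxolan-2-one | O=C1OC[C@H](Cc2ccc(OC(C)(C)C)cc2)C1 | intermediate
6 | (3R,4R)-4-(4-tert-butoxybenzyl)-3-methyloxolan-2-one | O=C1OC[C@H](Cc2ccc(OC(C)(C)C)cc2)[C@H]1C | intermediate
7 | (3R,4R)-4-(3,5-dibromo-4-hydroxybenzyl)-3-methyloxolan-2-one | O=C1OC[C@H](Cc2cc(Br)c(O)c(Br)c2)[C@H]1C | intermediate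
8 | 2-(4-bromophenoxy)oxane (THP ether of 4-bromophenol, racemic acetal) | Brc1ccc(OC2CCCCO2)cc1 | starting material
9 | [4-(oxan-2-yloxy)phenyl]magnesium bromide | Br[Mg]c1ccc(OC2CCCCO2)cc1 | intermediate
10 | (2R,3R)-3-(3,5-dibromo-4-hydroxybenzyl)-4-hydroxy-2-methyl-1-[4-(oxan-2-yloxy)phenyl]butan-1-one | OC[C@H](Cc1cc(Br)c(O)c(Br)c1)[C@@H](C)C(=O)c1ccc(OC2CCCCO2)cc1 | intermediate
11 | (2R,3R)-2-(3,5-dibromo-4-hydroxybenzyl)-3-methyl-4-[4-(oxan-2-yloxy)phenyl]butane-1,4-diol (C4 epimers) | OC[C@H](Cc1cc(Br)c(O)c(Br)c1)[C@@H](C)C(O)c1ccc(OC2CCCCO2)cc1 | intermediate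
12 | (2R,3R,4R)-4-(3,5-dibromo-4-hydroxybenzyl)-2-(4-hydroxyphenyl)-3-methyloxolane | Oc1ccc([C@@H]2OC[C@H](Cc3cc(Br)c(O)c(Br)c3)[C@H]2C)cc1 | intermediate
13 | (2R,3R,4R)-2-(3-bromo-4-hydroxyphenyl)-4-(3,5-dibromo-4-hydroxybenzyl)-3-methyloxolane | Oc1ccc([C@@H]2OC[C@H](Cc3cc(Br)c(O)c(Br)c3)[C@H]2C)cc1Br | intermediate
14 | (2R,3R,4R)-2-(4-hydroxy-3-methoxyphenyl)-4-(4-hydroxy-3,5-dimethoxybenzyl)-3-methyloxolane | COc1cc([C@@H]2OC[C@H](Cc3cc(OC)c(O)c(OC)c3)[C@H]2C)ccc1O | target

## Step count and risks
Total steps: 7. Longest linear sequence: 7 (1 or 2 to 14).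

**Step 2 (the new step).**
- Risk: attack at the β-branched CH2 may be slow. Polyether or polyester formation may compete, and the ee may be modest. Crystalline 7 offers a point for ee upgrade.
- Fallback: known chemistry, setting out from 2 and coming back at 5.
- Aryl bromide 2 is joined to commercial 3-(bromomethyl)cyclobutan-1-one (O=C1CC(CBr)C1) by nickel-catalysed reductive cross-electrophile coupling (NiBr2(dme), 4,4'-di-tert-butyl-2,2'-bipyridine, Zn, NaI, DMA, 60 °C). This gives 3-(4-tert-butoxybenzyl)cyclobutan-1-one F1.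
- The prochiral ketone is then desymmetrised by an established enantioselective Baeyer–Villiger ring expansion (Sc(OTf)3 with a chiral N,N'-dioxide ligand and m-CPBA, or a cyclohexanone monooxygenase). This delivers lactone 5.

**Step 5.**
- Risk: a second addition of 9 to ketone 10, partial epimerisation next to the ketone, or incomplete control at C2 in the one-flask sequence.
- Fallback: sets out from 7 and comes back at 11.
- DIBAL-H (2.2 equiv, CH2Cl2, −78 °C) reduces 7 to (3R,4R)-4-(3,5-dibromo-4-hydroxybenzyl)-3-methyloxolan-2-ol F2.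
- The open hydroxy aldehyde form of F2 can take up Grignard reagent 9 (3.5 equiv, THF, 0 °C) only once, which gives diol 11.
- Diol 11 is isolated and closed to 12 in a separate equilibrating acid step (camphorsulfonic acid or HCl, wet THF, rt).

**Step 7.**
- Risk: incomplete exchange or hydrodebromination at one of three sites, and slow quinone-methide chemistry of the free phenoxides at 105 °C.
- Fallback: sets out from 13 and comes back at 14.
- Both phenols are benzylated (BnBr, K2CO3, DMF) to give (2R,3R,4R)-2-[4-(benzyloxy)-3-bromophenyl]-4-[4-(benzyloxy)-3,5-dibromobenzyl]-3-methyloxolane F3.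
- The three bromides are exchanged by palladium-catalysed C–O coupling ([Pd(allyl)Cl]2, tBuBrettPhos, NaOtBu, MeOH–dioxane, 60 °C). This gives (2R,3R,4R)-2-[4-(benzyloxy)-3-methoxyphenyl]-4-[4-(benzyloxy)-3,5-dimethoxybenzyl]-3-methyloxolane F4.
- Hydrogenolysis (H2, Pd/C, EtOAc, 1 atm) then gives 14.

## Further compounds
F1 | step 2 | 3-(4-tert-butoxybenzyl)cyclobutan-1-one | O=C1CC(Cc2ccc(OC(C)(C)C)cc2)C1
F2 | step 5 | (3R,4R)-4-(3,5-dibromo-4-hydroxybenzyl)-3-methyloxolan-2-ol (anomers) | OC1OC[C@H](Cc2cc(Br)c(O)c(Br)c2)[C@H]1C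
F3 | step 7 | (2R,3R,4R)-2-[4-(benzyloxy)-3-bromophenyl]-4-[4-(benzyloxy)-3,5-dibromobenzyl]-3-methyloxolane | c1ccccc1COc1ccc([C@@H]2OC[C@H](Cc3cc(Br)c(OCc4ccccc4)c(Br)c3)[C@H]2C)cc1Br
F4 | step 7 | (2R,3R,4R)-2-[4-(benzyloxy)-3-methoxyphenyl]-4-[4-(benzyloxy)-3,5-dimethoxybenzyl]-3-methyloxolane | c1ccccc1COc1ccc([C@@H]2OC[C@H](Cc3cc(OC)c(OCc4ccccc4)c(OC)c3)[C@H]2C)cc1OC
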